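Ring B of the target is read as a masked 2-methylcyclohexane-1,3-dione: C7 carries oxygen, C9 (sp2, flanked by quaternary C10) can be a ketone, and C8 lies between them. Both rings are therefore closed in one base-mediated Michael–Claisen cascade of an acyclic keto enoate: the C10 enolate adds to C5 (ring A), then the C8 enolate acylates the ester carbon C7 (ring B). The precursor, methyl (2E,5S)-5-methoxy-4,4,8-trimethyl-9-oxoundec-2-enoate, is an epimeric mixture that converges. The hindered C9 carbonyl of the dione then accepts the citronellol-derived side chain by Stork–Danheiser transposition, and Luche reduction sets C7.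

Key step: step 5

Remark: positions are cited in labdane numbering (rings C1–C10, side chain C11–C16, C17 on C8, C18/C19 on C4, C20 on C10); compounds 4, 7, 8 and 10 are carried as mixtures of epimers at the future C10, which step 5 erases.

Step 1
Reactants: 1 pentan-3-one; 2 acrolein
Product: 4 4-methyl-5-oxoheptanal (racemic), via pyrrolidine enamine 3 (not isolated)
Conditions: pyrrolidine, TsOH (cat.), PhMe, reflux, Dean–Stark; then acrolein, 1,4-dioxane, 0 °C to rt; then AcOH/NaOAc, H2O
Reagents that add atoms: water, O
Why: Stork enamine Michael addition, in which the symmetric ketone can give only one regioisomer and buffered hydrolysis should release the keto aldehyde before it aldolises; the new stereocenter is racemic and is erased in step 5.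

Step 2
Reactants: 4 4-methyl-5-oxoheptanal; 5 (3-methylbut-2-en-1-yl)magnesium chloride
Product: 7 (7S)-7-hydroxy-4,8,8-trimethyldec-9-en-3-one, via O-boryl carbinol 6 (not isolated)
Conditions: (+)-B-methoxydiisopinocampheylborane (from (−)-α-pinene), Et2O, −78 °C to rt; then 4, −78 °C; then NaOH, H2O2, 0 °C to rt
Reagents that add atoms: none
Why: Brown asymmetric prenylboration through a chair six-membered transition state with allyl transfer at the γ-carbon, in which the aldehyde should react far faster than the ketone at −78 °C and the isopinocampheyl groups from (−)-α-pinene direct the 1,1-dimethylallyl group to the face that gives the (S)-carbinol (future C3).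

Step 3
Reactants: 7 (7S)-7-hydroxy-4,8,8-trimethyldec-9-en-3-one
Product: 8 (7S)-7-methoxy-4,8,8-trimethyldec-9-en-3-one
Conditions: MeOTf, 2,6-di-tert-butyl-4-methylpyridine, CH2Cl2, 0 °C to rt
Reagents that add atoms: methyl trifluoromethanesulfonate, COS(=O)(=O)C(F)(F)F
Why: O-methylation of a hindered secondary alcohol under non-basic conditions, so that the enolisable ketone is not alkylated and the carbinol center is retained.

Step 4
Reactants: 8 (7S)-7-methoxy-4,8,8-trimethyldec-9-en-3-one; 9 methyl acrylate
Product: 10 methyl (2E,5S)-5-methoxy-4,4,8-trimethyl-9-oxoundec-2-enoate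
Conditions: methyl acrylate (5 equiv), second-generation Hoveyda–Grubbs catalyst RuCl2(H2IMes)(=CH-C6H4-2-OiPr) (5 mol %), PhMe, 80 °C
Reagents that add atoms: none
Why: Olefin cross-metathesis, in which the vinyl group on the quaternary carbon cannot homodimerise and excess acrylate should lead to the thermodynamically preferred (E)-enoate.

Step 5
Reactants: 10 methyl (2E,5S)-5-methoxy-4,4,8-trimethyl-9-oxoundec-2-enoate
Product: 13 (3S,5S,10S)-3-methoxy-4,4,8,10-tetramethyl-trans-decalin-7,9-dione (3β-OCH3; 5α-H; 10β-CH3), via monocyclic Michael adduct 11 (not isolated), via potassium diketonate 12 (not isolated)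
Conditions: KOtBu (2.5 equiv), t-BuOH, THF, 0 °C to 40 °C; then 1 M HCl
Reagents that add atoms: none
Why: Under equilibrating KOtBu/t-BuOH both C10 epimers of 10 give the same tetrasubstituted C10 enolate, the only enolate that can reach C5 through a six-membered transition state; it adds to C5 of the (E)-enoate (6-exo-trig, closes ring A), proton transfer then places the charge at C8, and the C8 enolate acylates the ester carbon C7 (6-exo-trig Dieckmann closure of ring B, methoxide lost). The closest known reaction type is the Michael–Claisen [3+3] annulation of ketones with enoates to cyclohexane-1,3-diones, run here intramolecularly. Deprotonation of the 2-methyl-1,3-dione to 12 is the thermodynamic sink that pulls the reversible, congested conjugate addition forward and makes the step stereoconvergent with respect to the racemic α-carbon. C5 should be set by C3 through a chair transition state for ring A with the methoxy group and the enoate arm both equatorial (cis-1,3), and C10 relative to C5 because the enolate carbon C9 takes the less crowded equatorial site gauche to the acceptor arm (potassium bridging enolate and ester oxygens) while the methyl goes axial, which gives the trans ring fusion. The step needs C10 to react before C8 and no competing dienolate: ring size secures the first (attack of C8 on C5 would be an eight-membered closure) and the quaternary C4, which leaves the enoate without γ-hydrogen, the second.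

Step 6
Reactants: 13 (3S,5S,10S)-3-methoxy-4,4,8,10-tetramethyl-trans-decalin-7,9-dione
Product: 14 (3S,5S,10S)-7-isobutoxy-3-methoxy-4,4,8,10-tetramethyl-trans-decal-7-en-9-one
Conditions: i-BuOH, TsOH·H2O (cat.), PhMe, reflux, Dean–Stark
Reagents that add atoms: 2-methylpropan-1-ol, CC(C)CO
Why: Acid-catalysed enol etherification of a 1,3-dione (vinylogous ester formation), in which the alcohol should add at the less hindered C7 carbonyl because C9 is shielded by the quaternary C10, as known for 2,4,4-trimethylcyclohexane-1,3-dione.

Step 7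
Reactants: 15 (S)-citronellol
Product: 16 tert-butyl{[(3S)-3,7-dimethyloct-6-en-1-yl]oxy}dimethylsilane
Conditions: TBSCl, imidazole, CH2Cl2, rt
Reagents that add atoms: tert-butyldimethylsilyl chloride, CC(C)(C)[Si](C)(C)Cl
Why: Standard silylation of a primary alcohol, which leaves the remote stereocenter (future C13) untouched.

Step 8
Reactants: 16 tert-butyl{[(3S)-3,7-dimethyloct-6-en-1-yl]oxy}dimethylsilane
Product: 17 (4S)-6-[(tert-butyldimethylsilyl)oxy]-4-methylhexanoic acid
Conditions: RuCl3·3H2O (2 mol %), NaIO4 (4 equiv), EtOAc/MeCN/H2O, rt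
Reagents that add atoms: sodium periodate, [Na+].[O-]I(=O)(=O)=O; water, O
Why: Ruthenium tetroxide oxidative cleavage of the trisubstituted alkene, which should give the carboxylic acid and acetone while the primary silyl ether survives.

Step 9
Reactants: 17 (4S)-6-[(tert-butyldimethylsilyl)oxy]-4-methylhexanoic acid
Product: 18 tert-butyl{[(3R)-5-iodo-3-methylpentyl]oxy}dimethylsilane
Conditions: PhI(OAc)2, I2, cyclohexane, hν, 80 °C
Reagents that add atoms: iodine, II
Why: Suárez iododecarboxylation (acyl hypoiodite, radical decarboxylation, iodine atom transfer), which shortens the chain by one carbon to the primary iodide without touching the stereocenter; the descriptor changes only by priority.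

Step 10
Reactants: 14 (3S,5S,10S)-7-isobutoxy-3-methoxy-4,4,8,10-tetramethyl-trans-decal-7-en-9-one; 18 tert-butyl{[(3R)-5-iodo-3-methylpentyl]oxy}dimethylsilane
Product: 21 (3S,5R,10S,13S)-15-hydroxy-3-methoxylabd-8-en-7-one, via alkyllithium 19 (not isolated), via lithium carbinolate 20 (not isolated)
Conditions: 18, t-BuLi (2.0 equiv), Et2O/pentane, −78 °C; then 14, −78 to 0 °C; then 2 M HCl, THF, rt
Reagents that add atoms: water, O
Why: Stork–Danheiser alkylative 1,3-carbonyl transposition, in which the primary alkyllithium from lithium–iodine exchange adds 1,2 to the C9 carbonyl (no α-hydrogen at C10) and aqueous acid ionises the tertiary allylic carbinol, hydrolyses the enol ether to the C7 ketone with the tetrasubstituted C8=C9 alkene, and removes the silyl ether.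

Step 11
Reactants: 21 (3S,5R,10S,13S)-15-hydroxy-3-methoxylabd-8-en-7-one
Product: 22 (3S,5R,7S,10S,13S)-3-methoxylabd-8-ene-7,15-diol
Conditions: NaBH4, CeCl3·7H2O, MeOH, −78 to 0 °C
Reagents that add atoms: none
Why: Luche 1,2-reduction of the enone, in which axial hydride delivery on the α face (away from the angular 10β-methyl) should give the equatorial 7β-alcohol (7S).

Step 12
Reactants: 22 (3S,5R,7S,10S,13S)-3-methoxylabd-8-ene-7,15-diol
Product: 23 (3S,5R,7S,10S,13S)-3-methoxylabd-8-ene-7,15-diyl diacetate (target)
Conditions: Ac2O, pyridine, DMAP (cat.), CH2Cl2, rt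
Reagents that add atoms: acetic anhydride, CC(=O)OC(C)=O
Why: DMAP-catalysed acetylation of the primary and the allylic secondary hydroxyl, which creates no stereocenter and should not ionise the allylic position under basic conditions.

Compound list
1 | pentan-3-one | CCC(=O)CC | starting material
2 | acrolein | C=CC=O | starting material
3 | 1-(pent-2-en-3-yl)pyrrolidine (E/Z mixture) | CC=C(CC)N1CCCC1 | intermediate
4 | 4-methyl-5-oxoheptanal (racemic) | CCC(=O)C(C)CCC=O | intermediate
5 | (3-methylbut-2-en-1-yl)magnesium chloride | CC(C)=CC[Mg]Cl | starting material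
6 | O-(diisopinocampheylboryl) derivative of 7 | CCC(=O)C(C)CC[C@H](OB([C@H]1C[C@H]2C[C@@H]([C@@H]1C)C2(C)C)[C@H]1C[C@H]2C[C@@H]([C@@H]1C)C2(C)C)C(C)(C)C=C | intermediate
7 | (7S)-7-hydroxy-4,8,8-trimethyldec-9-en-3-one (C4 epimers) | CCC(=O)C(C)CC[C@H](O)C(C)(C)C=C | intermediate
8 | (7S)-7-methoxy-4,8,8-trimethyldec-9-en-3-one (C4 epimers) | CCC(=O)C(C)CC[C@H](OC)C(C)(C)C=C | intermediate
9 | methyl acrylate | C=CC(=O)OC | starting material
10 | methyl (2E,5S)-5-methoxy-4,4,8-trimethyl-9-oxoundec-2-enoate (C8 epimers) | CCC(=O)C(C)CC[C@H](OC)C(C)(C)/C=C/C(=O)OC | intermediate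
11 | methyl 2-[(1S,3S,6S)-3-methoxy-2,2,6-trimethyl-6-propanoylcyclohexyl]acetate | CO[C@H]1CC[C@](C)(C(=O)CC)[C@@H](CC(=O)OC)C1(C)C | intermediate
12 | potassium enolate of 13 | CO[C@H]1CC[C@]2(C)C(=O)C(C)=C([O-])C[C@H]2C1(C)C.[K+] | intermediate
13 | (3S,5S,10S)-3-methoxy-4,4,8,10-tetramethyl-trans-decalin-7,9-dione (3β-OCH3, 5α-H, 10β-CH3; C8 enolisable) | CO[C@H]1CC[C@]2(C)C(=O)C(C)C(=O)C[C@H]2C1(C)C | intermediate
14 | (3S,5S,10S)-7-isobutoxy-3-methoxy-4,4,8,10-tetramethyl-trans-decal-7-en-9-one | CO[C@H]1CC[C@]2(C)C(=O)C(C)=C(OCC(C)C)C[C@H]2C1(C)C | intermediate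
15 | (S)-citronellol, (3S)-3,7-dimethyloct-6-en-1-ol | C[C@@H](CCC=C(C)C)CCO | starting material
16 | tert-butyl{[(3S)-3,7-dimethyloct-6-en-1-yl]oxy}dimethylsilane | C[C@@H](CCC=C(C)C)CCO[Si](C)(C)C(C)(C)C | intermediate
17 | (4S)-6-[(tert-butyldimethylsilyl)oxy]-4-methylhexanoic acid | C[C@@H](CCC(=O)O)CCO[Si](C)(C)C(C)(C)C | intermediate
18 | tert-butyl{[(3R)-5-iodo-3-methylpentyl]oxy}dimethylsilane | C[C@@H](CCI)CCO[Si](C)(C)C(C)(C)C | intermediate
19 | {(3S)-5-[(tert-butyldimethylsilyl)oxy]-3-methylpentyl}lithium | C[C@@H](CC[Li])CCO[Si](C)(C)C(C)(C)C | intermediate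
20 | lithium alkoxide of the C9 carbinol from 14 and 19 (C9 configuration immaterial) | CO[C@H]1CC[C@]2(C)C([O-])(CC[C@H](C)CCO[Si](C)(C)C(C)(C)C)C(C)=C(OCC(C)C)C[C@H]2C1(C)C.[Li+] | intermediate
21 | (3S,5R,10S,13S)-15-hydroxy-3-methoxylabd-8-en-7-one | CO[C@H]1CC[C@]2(C)C(CC[C@H](C)CCO)=C(C)C(=O)C[C@H]2C1(C)C | intermediate
22 | (3S,5R,7S,10S,13S)-3-methoxylabd-8-ene-7,15-diol | CO[C@H]1CC[C@]2(C)C(CC[C@H](C)CCO)=C(C)[C@@H](O)C[C@H]2C1(C)C | intermediate
23 | (3S,5R,7S,10S,13S)-3-methoxylabd-8-ene-7,15-diyl diacetate | CO[C@H]1CC[C@]2(C)C(CC[C@H](C)CCOC(C)=O)=C(C)[C@@H](OC(C)=O)C[C@H]2C1(C)C | target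

Total step count: 12. Longest linear sequence: 9 steps (steps 1–6 and 10–12); steps 7–9 build the side chain and join at step 10.

Steps most likely to fail

Step 5. The conjugate addition may show low facial selectivity, because a methoxy group next to the gem-dimethyl carbon prefers the equatorial position only weakly, so the relay from C3 to C5 may be poor. The C5–C10 bond also forms between two congested carbons and may be slow. The fallback replaces substrate control by reagent control and separates the two bond formations. It sets out from 10 and comes back to the route at 11. Compound 10 is condensed with (R)-1-phenylethylamine (TsOH cat., PhMe, Dean–Stark) to the ketimine of 10 F1. On warming (THF, 60 °C) its more substituted secondary enamine tautomer should add to the tethered enoate in an aza-ene-type chair transition state on the face away from the phenyl group (deracemising Michael addition of chiral imines), giving the cyclised ring-A ketimine F2. Hydrolysis with aqueous AcOH gives the keto ester 11, now isolated, and KOtBu/t-BuOH closes ring B by Dieckmann condensation to 13.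

Step 10. The alkyllithium may deprotonate C6 (γ to the carbonyl), or 1,2-addition at the C9 carbonyl, shielded by C10 and the C8 methyl, may not proceed, so that 14 is recovered. The fallback replaces carbonyl addition by cross-coupling. It sets out from 14 and 18 and comes back at 21. Compound 14 is deprotonated at C6 with KN(SiMe3)2 (THF, −78 °C) and the extended enolate is O-sulfonylated with PhNTf2 to the 9-triflyloxy-7-isobutoxy-6,8-diene F3. Iodide 18 is converted with Zn dust and LiCl (THF) into the alkylzinc iodide F4. Negishi coupling of F3 and F4 with PdCl2(dppf) gives the 9-alkyl dienol ether F5, and 2 M HCl in THF hydrolyses the enol ether and the silyl ether to 21.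

Step 4. Initiation and turnover at the vinyl group on the quaternary carbon may be slow, so that catalyst decomposition and acrylate dimerisation take over. The fallback uses cleavage and olefination instead of metathesis. It sets out from 8 and comes back at 10. Ozonolysis of 8 (O3, CH2Cl2/MeOH, −78 °C; then Me2S) gives the α-quaternary aldehyde (3S)-3-methoxy-2,2,6-trimethyl-7-oxononanal F6. Wittig olefination with methyl (triphenylphosphoranylidene)acetate (PhMe, 80 °C) should give the (E)-enoate 10, the ketone being inert to the stabilised ylide.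

Further compounds
F1 | step 5 | ketimine of 10 with (R)-1-phenylethylamine | CCC(=N[C@H](C)c1ccccc1)C(C)CC[C@H](OC)C(C)(C)/C=C/C(=O)OC
F2 | step 5 | (R)-1-phenylethyl ketimine of 11 | CO[C@H]1CC[C@](C)(C(CC)=N[C@H](C)c2ccccc2)[C@@H](CC(=O)OC)C1(C)C
F3 | step 10 | (3S,5S,10S)-7-isobutoxy-3-methoxy-4,4,8,10-tetramethyl-decalin-6,8-dien-9-yl trifluoromethanesulfonate | CO[C@H]1CC[C@]2(C)C(OS(=O)(=O)C(F)(F)F)=C(C)C(OCC(C)C)=C[C@H]2C1(C)C
F4 | step 10 | {(3R)-5-[(tert-butyldimethylsilyl)oxy]-3-methylpentyl}zinc iodide | C[C@@H](CC[Zn]I)CCO[Si](C)(C)C(C)(C)C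
F5 | step 10 | 7-isobutoxy-3-methoxy-15-[(tert-butyldimethylsilyl)oxy]labda-6,8-diene | CO[C@H]1CC[C@]2(C)C(CC[C@H](C)CCO[Si](C)(C)C(C)(C)C)=C(C)C(OCC(C)C)=C[C@H]2C1(C)C
F6 | step 4 | (3S)-3-methoxy-2,2,6-trimethyl-7-oxononanal | CCC(=O)C(C)CC[C@H](OC)C(C)(C)C=O
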